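The runs are calculated for an exercise; noise was put on by code.

1.21 /min is the first-order rate of Friday's starting material, and our quick number for you begins there.

| flask | starting material | first nucleophile | second nucleophile | protic impurity | remark | time |
|---|---|---|---|---|---|---|
| Friday's | 0.050 M | 0.12 M | 0.25 M | 2 mM | run made earlier |  |
| Thursday's | 0.20 M | 0.12 M | 0.25 M | 2 mM | run made earlier |  |
| Sunday's | 0.10 M | 0.12 M | 0.25 M | 4 mM | run made earlier |  |
| flask | 0.10 M | 0.120 M | 0.250 M | 2.00 mM |  | 40 min |

- Friday's (time / min: target / %, starting material / %): 0.333: 12.5, 66.8; 0.667: 19.2, 44.5; 1.33: 21.4, 20.0; 3.00: 13.5, 3.4; 6.00: 3.5, 0.7; 15.0: 0.6, 0; 30.0: 0.3, 0.3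
- Thursday's (time / min: target / %, starting material / %): 0.333: 12.2, 67.9; 0.667: 18.3, 43.8; 1.33: 21.0, 20.5; 3.00: 19.1, 3.4; 6.00: 14.0, 0.3; 15.0: 8.0, 0; 30.0: 5.7, 0.1
- Sunday's (time / min: target / %, starting material / %): 0.333: 11.8, 66.8; 1.00: 21.2, 30.9; 3.00: 15.0, 2.3; 10.0: 3.2, 0.8; 30.0: 0, 0

(standard deviation of a reading: 0.5 percentage points)

* time, not beyond 40 min, at which the flask holds most target
* the amount of target, in percent of the starting material charged, at that time

- reactions considered so far: starting material -> intermediate; first nucleophile + intermediate -> target; second nucleophile + intermediate -> other capture product; intermediate -> solvolysis product; second nucleophile + protic impurity -> quenched reagent; first nucleophile + target -> over-reaction product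

Friday's target later falls at 0.450 /min, read between 3.00 min and 6.00 min, but over that stretch Thursday's falls at 0.104 /min, and Sunday's, at the flask's 1.20 equivalents of first nucleophile, at 0.221 /min between 3.00 min and 10.0 min, so the late loss is no constant, pseudo-first-order rate. Up to 1.33 min, though, Friday's 21.4 % and Thursday's 21.0 % stand 0.4 percentage points apart, so for the rise we borrow Friday's figure as a rough working loss. Now feed target from the starting material through a fixed capture share and remove it at that loss rate. Integrating gives a rise and fall whose top comes at the logarithm of the two rates' ratio divided by their difference: 1.30 min. At the top, feed equals loss, and the height is the capture share times the exponential of minus loss rate times top time. We call this the peak factor, the height of the top over the capture share, 0.557. Friday's reading of 21.4 % divided by it implies a capture share of 0.384. Both nucleophile charges match in the flask, so we commit to that same height near 1.30 min.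

Your forecast stands at 1.3 min and 21.7 %, on the view that “The flask should therefore resemble Sunday's run”.

The flask reaches 21.5 % at 1.28 min, with 21.5 % of the starting material still there.

    starting material → intermediate (k = 0.0200 /s)
    first nucleophile + intermediate → target (k = 16.0 /M/s)
    second nucleophile + intermediate → other capture product (k = 3.70 /M/s)
    intermediate → solvolysis product (k = 1.50 /s)
    second nucleophile + protic impurity → quenched reagent (k = 0.330 /M/s)
    first nucleophile + target → over-reaction product (k = 0.0890 /M/s)

Divided by the peak factor 0.557, that height gives a capture share of 0.387. For a neighbouring flask charged with 0.20 M of first nucleophile we scale both the capture odds and the working loss by 1.67. Its loss rate becomes 0.750 /min, its top 1.04 min, its peak factor 0.459 and its share 0.513. Their product is 23.5 %, and that neighbour's simulated best is 22.9 %.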